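**Retrosynthetic overview**

1. The target is traced back, by fluoride removal of two 2-(trimethylsilyl)ethyl groups and by C5 acylation (ortho-formylation, isopropyl addition, oxidation), to a 7-(pyranonylmethyl)-6-alkoxy-2-isopropenyl-2,3-dihydrobenzofuran-4-ol.
2. Key disconnection of the benzene ring (ring A; numbering O1, C2, C3, C3a, C4–C7, C7a). The feature used is the enol ether O1–C7a=C3a that ring A shares with the dihydrofuran ring (ring B). It is read as the alkoxyvinyl arm of a vinylketene whose ketene carbon is C4 and whose α-carbon C7 already carries the pyranonylmethyl group; C5 and the oxygenated C6 come from an ynol ether (bonds C7a–C7 by Wolff shift, C4–C5, C6–C7, C3a–C4).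
3. The diazo ketone comes by deacylative diazo transfer from the ketone made from C5-lithiated (R)-2-isopropenyl-2,3-dihydrofuran and the Weinreb amide of the pyranone propanoic acid.
4. Ring B comes from (R)-γ-isopropenyl-γ-butyrolactone (a Corey–Bakshi–Shibata reduction sets the only stereocentre). The pyranone (ring C) comes from 3-pentanone and malonyl dichloride, then C3 Michael addition and O4 Mitsunobu alkylation.
5. Order of ring formation: ring C and ring B in separate branches, ring A last, in the key step.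

Key step: step 11

Remark: both masked oxygens carry 2-(trimethylsilyl)ethyl groups (one delivered by the ynol ether, one on the pyranone), because boron trihalides are expected to open the allylic C2–O1 bond of a 2-isopropenyl-2,3-dihydrobenzofuran, whereas fluoride leaves it alone.

**Route**

Step 1
Reactants: 1 methyl 4-chloro-4-oxobutanoate; 2 isopropenylmagnesium bromide
Product: 3 methyl 5-methyl-4-oxohex-5-enoate
Conditions: 2 (1.0 equiv, slow addition), CuBr·SMe2 (5 mol %), THF, −78 °C
Reagents that add atoms: none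
Why: Copper-catalysed acylation of a Grignard reagent by an acid chloride is far faster at −78 °C than attack on the methyl ester or on the ketone formed, so the isopropenyl ketone should be obtained without over-addition.

Step 2
Reactants: 3 methyl 5-methyl-4-oxohex-5-enoate
Product: 5 (R)-5-(prop-1-en-2-yl)dihydrofuran-2(3H)-one, via hydroxy ester 4 (not isolated)
Conditions: (S)-2-butyl-CBS-oxazaborolidine (15 mol %), catecholborane, toluene, −78 °C; MeOH; then p-TsOH·H2O (cat.), CH2Cl2, 20 °C
Reagents that add atoms: none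
Why: In this Corey–Bakshi–Shibata reduction the isopropenyl group acts as the large substituent, so the (S)-oxazaborolidine should deliver hydride to the face that gives the R carbinol (the same sense as acetophenone to (R)-1-phenylethanol), catecholborane avoids hydroboration of the alkene, and acid-catalysed lactonisation of the γ-hydroxy ester follows.

Step 3
Reactants: 5 (R)-5-(prop-1-en-2-yl)dihydrofuran-2(3H)-one
Product: 6 (5R)-5-(prop-1-en-2-yl)tetrahydrofuran-2-ol (mixture of anomers)
Conditions: i-Bu2AlH (1.1 equiv), CH2Cl2, −78 °C; aq potassium sodium tartrate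
Reagents that add atoms: none
Why: Partial reduction of a γ-lactone with i-Bu2AlH stops at the tetrahedral aluminium alkoxide at −78 °C and gives the lactol without touching the stereocentre.

Step 4
Reactants: 6 (5R)-5-(prop-1-en-2-yl)tetrahydrofuran-2-ol
Product: 8 (R)-2-(prop-1-en-2-yl)-2,3-dihydrofuran, via lactol mesylate 7 (not isolated)
Conditions: MsCl, Et3N, CH2Cl2, −40 °C → reflux
Reagents that add atoms: none
Why: Mesylation of the anomeric hydroxyl and amine-mediated elimination through the oxocarbenium ion is the standard dehydration of a 2-deoxy lactol to the cyclic enol ether, and no bond at C2 is broken.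

Step 5
Reactants: 9 3-pentanone; 10 malonyl dichloride
Product: 11 6-ethyl-4-hydroxy-5-methyl-2H-pyran-2-one
Conditions: 9 (excess, as solvent), 0 → 45 °C
Reagents that add atoms: none
Why: Condensation of a dialkyl ketone with malonyl dichloride (C-acylation of the enol, then O-acylative ring closure) is the classical one-step entry to 5,6-dialkyl-4-hydroxy-2-pyranones.

Step 6
Reactants: 11 6-ethyl-4-hydroxy-5-methyl-2H-pyran-2-one; 12 N-methoxy-N-methylacrylamide
Product: 13 3-(6-ethyl-4-hydroxy-5-methyl-2-oxo-2H-pyran-3-yl)-N-methoxy-N-methylpropanamide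
Conditions: DBU (1.0 equiv), MeCN, 70 °C; then 1 M HCl
Reagents that add atoms: none
Why: Base-mediated Michael addition of a cyclic 1,3-dicarbonyl-type enolate through its carbon C3 to an acrylamide is classical, and re-formation of the stabilised 4-oxidopyranone drives it.

Step 7
Reactants: 13 3-(6-ethyl-4-hydroxy-5-methyl-2-oxo-2H-pyran-3-yl)-N-methoxy-N-methylpropanamide; 14 2-(trimethylsilyl)ethanol
Product: 15 3-{6-ethyl-5-methyl-2-oxo-4-[2-(trimethylsilyl)ethoxy]-2H-pyran-3-yl}-N-methoxy-N-methylpropanamide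
Conditions: PPh3, DIAD, THF, 0 → 20 °C
Reagents that add atoms: none
Why: Mitsunobu O-alkylation of the acidic 4-hydroxyl of a 4-hydroxy-2-pyranone with a primary alcohol should give the 4-alkoxy-2-pyranone, since C3 is blocked and alkylation at the lactone oxygen is the disfavoured mode.

Step 8
Reactants: 8 (R)-2-(prop-1-en-2-yl)-2,3-dihydrofuran; 15 3-{6-ethyl-5-methyl-2-oxo-4-[2-(trimethylsilyl)ethoxy]-2H-pyran-3-yl}-N-methoxy-N-methylpropanamide
Product: 17 (R)-3-{6-ethyl-5-methyl-2-oxo-4-[2-(trimethylsilyl)ethoxy]-2H-pyran-3-yl}-1-[5-(prop-1-en-2-yl)-4,5-dihydrofuran-2-yl]propan-1-one, via lithiated dihydrofuran 16 (not isolated)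
Conditions: 8 (1.5 equiv), t-BuLi (1.4 equiv), THF, −78 → 0 °C; then 15 (1.0 equiv), −78 °C; aq NH4Cl
Reagents that add atoms: none
Why: α-Lithiation of a cyclic enol ether at its oxygen-bearing vinylic carbon followed by acylation with a Weinreb amide (chelated tetrahedral intermediate, no over-addition) is standard, and the fully substituted 4-alkoxy-2-pyranone should not compete at −78 °C.

Step 9
Reactants: 17 (R)-3-{6-ethyl-5-methyl-2-oxo-4-[2-(trimethylsilyl)ethoxy]-2H-pyran-3-yl}-1-[5-(prop-1-en-2-yl)-4,5-dihydrofuran-2-yl]propan-1-one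
Product: 19 (R)-2-diazo-3-{6-ethyl-5-methyl-2-oxo-4-[2-(trimethylsilyl)ethoxy]-2H-pyran-3-yl}-1-[5-(prop-1-en-2-yl)-4,5-dihydrofuran-2-yl]propan-1-one, via trifluoroacetyl diketone 18 (not isolated)
Conditions: LiN(SiMe3)2, THF, −78 °C; CF3CO2CH2CF3; cold dilute HCl work-up; then MsN3, Et3N, H2O (1 equiv), MeCN, 20 °C
Reagents that add atoms: methanesulfonyl azide, CS(=O)(=O)N=[N+]=[N-]
Why: Detrifluoroacetylative diazo transfer (kinetic enolisation at the only α-CH2, C-trifluoroacetylation, then sulfonyl azide transfer with loss of the trifluoroacetyl group) is the established way to α-diazo ketones from enones that resist direct Regitz transfer.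

Step 10
Reactants: 14 2-(trimethylsilyl)ethanol; 20 trichloroethylene
Product: 23 [2-(ethynyloxy)ethyl]trimethylsilane, via dichlorovinyl ether 21 (not isolated), via lithium alkynyl ether 22 (not isolated)
Conditions: KH, THF, 0 °C; 20, −50 → 20 °C; n-BuLi (2.4 equiv), −78 → −40 °C; MeOH, −78 °C
Reagents that add atoms: none
Why: Addition of the alkoxide to dichloroacetylene formed in situ gives the 1,2-dichlorovinyl ether, and n-BuLi then effects elimination and chlorine–lithium exchange to the lithium alkynyl ether, which is protonated; this is the general route from an alcohol to an alkoxyacetylene.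

Step 11
Reactants: 19 (R)-2-diazo-3-{6-ethyl-5-methyl-2-oxo-4-[2-(trimethylsilyl)ethoxy]-2H-pyran-3-yl}-1-[5-(prop-1-en-2-yl)-4,5-dihydrofuran-2-yl]propan-1-one; 23 [2-(ethynyloxy)ethyl]trimethylsilane
Product: 27 (R)-7-({6-ethyl-5-methyl-2-oxo-4-[2-(trimethylsilyl)ethoxy]-2H-pyran-3-yl}methyl)-2-(prop-1-en-2-yl)-6-[2-(trimethylsilyl)ethoxy]-2,3-dihydrobenzofuran-4-ol, via vinylketene 24 (not isolated), via cyclobutenone 25 (not isolated), via dienylketene 26 (not isolated)
Conditions: hν (350 nm lamps, Pyrex), 23 (3 equiv), ClCH2CH2Cl, 20 °C; volatiles removed; toluene, 80 °C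
Reagents that add atoms: none
Why: Excitation of 19 at its long-wavelength band expels N2 with 1,2-shift of the dihydrofuranyl carbon C7a from the carbonyl carbon to C7 (photo-Wolff rearrangement) to give the alkoxyvinylketene 24, and the polarised ketene–ynol ether (2+2) then joins the nucleophilic CH of 23 to the ketene carbon (C4–C5) and the oxygen-bearing alkyne carbon to C7 (C6–C7) to give cyclobutenone 25. Reversible conrotatory 4π opening of 25 breaks C4–C7 and gives dienylketene 26, and only the isomer with the dihydrofuranyl group turned inward can close, so the equilibrium should drain through it. Thermal disrotatory 6π electrocyclisation forms C3a–C4, which closes the six-membered carbocycle (ring A; the four-membered ring of 25 is transient), and enolisation gives the phenol. The closest known reaction is the photochemical Danheiser benzannulation of alkenyl, aryl and heteroaryl diazo ketones with alkoxy- and siloxyalkynes, the 2-furyl diazo ketone to benzofuranol case being the aromatic counterpart of this dihydrofuranyl substrate. No lasting stereocentre is created, and C2 takes part in no bond change, so its configuration is carried through. The step needs the (2+2) regiochemistry, fixed by the donor oxygen of the ynol ether, and a Wolff shift that outruns 1,2-hydride shift from the CH2 next to the carbene carbon, which direct unsensitised irradiation and the high migratory aptitude of the alkenyl group should favour; 350 nm light leaves the 4-alkoxy-2-pyranone unexcited.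

Step 12
Reactants: 27 (R)-7-({6-ethyl-5-methyl-2-oxo-4-[2-(trimethylsilyl)ethoxy]-2H-pyran-3-yl}methyl)-2-(prop-1-en-2-yl)-6-[2-(trimethylsilyl)ethoxy]-2,3-dihydrobenzofuran-4-ol
Product: 28 (R)-7-({6-ethyl-5-methyl-2-oxo-4-[2-(trimethylsilyl)ethoxy]-2H-pyran-3-yl}methyl)-4-hydroxy-2-(prop-1-en-2-yl)-6-[2-(trimethylsilyl)ethoxy]-2,3-dihydrobenzofuran-5-carbaldehyde
Conditions: MgCl2, Et3N, (CH2O)n, MeCN, reflux
Reagents that add atoms: paraformaldehyde (as formaldehyde), C=O
Why: In this magnesium-mediated ortho-formylation (Casnati–Skattebøl type) the magnesium phenoxide directs formaldehyde to C5, the only free ring carbon and ortho to the C4 hydroxyl, and a second formaldehyde oxidises the hydroxymethyl intermediate to the aldehyde.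

Step 13
Reactants: 28 (R)-7-({6-ethyl-5-methyl-2-oxo-4-[2-(trimethylsilyl)ethoxy]-2H-pyran-3-yl}methyl)-4-hydroxy-2-(prop-1-en-2-yl)-6-[2-(trimethylsilyl)ethoxy]-2,3-dihydrobenzofuran-5-carbaldehyde; 29 isopropylmagnesium chloride
Product: 30 (2R)-7-({6-ethyl-5-methyl-2-oxo-4-[2-(trimethylsilyl)ethoxy]-2H-pyran-3-yl}methyl)-5-(1-hydroxy-2-methylpropyl)-2-(prop-1-en-2-yl)-6-[2-(trimethylsilyl)ethoxy]-2,3-dihydrobenzofuran-4-ol (both carbinol epimers)
Conditions: 29 (4 equiv), CeCl3 (anhydrous), THF, −78 → −30 °C; aq NH4Cl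
Reagents that add atoms: none
Why: 1,2-Addition of the organocerium reagent made from the Grignard reagent and CeCl3 to the salicylaldehyde (after deprotonation of the phenol) should suppress β-hydride reduction and attack on the pyranone; the carbinol centre is formed without control and is removed in step 14.

Step 14
Reactants: 30 (2R)-7-({6-ethyl-5-methyl-2-oxo-4-[2-(trimethylsilyl)ethoxy]-2H-pyran-3-yl}methyl)-5-(1-hydroxy-2-methylpropyl)-2-(prop-1-en-2-yl)-6-[2-(trimethylsilyl)ethoxy]-2,3-dihydrobenzofuran-4-ol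
Product: 31 (R)-1-{7-({6-ethyl-5-methyl-2-oxo-4-[2-(trimethylsilyl)ethoxy]-2H-pyran-3-yl}methyl)-4-hydroxy-2-(prop-1-en-2-yl)-6-[2-(trimethylsilyl)ethoxy]-2,3-dihydrobenzofuran-5-yl}-2-methylpropan-1-one
Conditions: DMP, pyridine, CH2Cl2, 0 °C
Reagents that add atoms: none
Why: Dess–Martin oxidation converts the secondary benzylic alcohol into the aryl ketone under buffered, non-acidic conditions, and as the ring has no free position, oxidation of the phenol is not expected to compete.

Step 15
Reactants: 31 (R)-1-{7-({6-ethyl-5-methyl-2-oxo-4-[2-(trimethylsilyl)ethoxy]-2H-pyran-3-yl}methyl)-4-hydroxy-2-(prop-1-en-2-yl)-6-[2-(trimethylsilyl)ethoxy]-2,3-dihydrobenzofuran-5-yl}-2-methylpropan-1-one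
Product: 32 (R)-3-{[4,6-dihydroxy-5-(2-methylpropanoyl)-2-(prop-1-en-2-yl)-2,3-dihydrobenzofuran-7-yl]methyl}-6-ethyl-4-hydroxy-5-methyl-2H-pyran-2-one (CNP0206652.1)
Conditions: Bu4NF (6 equiv), THF, 20 → 45 °C, argon; pH 4 buffer
Reagents that add atoms: none
Why: Fluoride-induced β-elimination (attack at silicon, loss of ethylene) should free both masked oxygens, the vinylogous ester of the pyranone and the aryl ether ortho to the ketone both being good leaving groups, without acid, so the isopropenyl group and the allylic C2–O1 bond are untouched.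

**Compound list**

1 | methyl 4-chloro-4-oxobutanoate | COC(=O)CCC(=O)Cl | starting material
2 | isopropenylmagnesium bromide | C=C(C)[Mg]Br | starting material
3 | methyl 5-methyl-4-oxohex-5-enoate | COC(=O)CCC(=O)C(C)=C | intermediate
4 | methyl (R)-4-hydroxy-5-methylhex-5-enoate (hydroxy ester; not isolated) | C=C(C)[C@H](O)CCC(=O)OC | intermediate
5 | (R)-5-(prop-1-en-2-yl)dihydrofuran-2(3H)-one | C=C(C)[C@H]1CCC(=O)O1 | intermediate
6 | (5R)-5-(prop-1-en-2-yl)tetrahydrofuran-2-ol (anomers) | C=C(C)[C@H]1CCC(O)O1 | intermediate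
7 | (5R)-5-(prop-1-en-2-yl)tetrahydrofuran-2-yl methanesulfonate (lactol mesylate; not isolated) | C=C(C)[C@H]1CCC(OS(C)(=O)=O)O1 | intermediate
8 | (R)-2-(prop-1-en-2-yl)-2,3-dihydrofuran | C=C(C)[C@H]1CC=CO1 | intermediate
9 | 3-pentanone | CCC(=O)CC | starting material
10 | malonyl dichloride | O=C(Cl)CC(=O)Cl | starting material
11 | 6-ethyl-4-hydroxy-5-methyl-2H-pyran-2-one | CCc1oc(=O)cc(O)c1C | intermediate
12 | N-methoxy-N-methylacrylamide | C=CC(=O)N(C)OC | starting material
13 | 3-(6-ethyl-4-hydroxy-5-methyl-2-oxo-2H-pyran-3-yl)-N-methoxy-N-methylpropanamide | CCc1oc(=O)c(CCC(=O)N(C)OC)c(O)c1C | intermediate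
14 | 2-(trimethylsilyl)ethanol | C[Si](C)(C)CCO | starting material
15 | 3-{6-ethyl-5-methyl-2-oxo-4-[2-(trimethylsilyl)ethoxy]-2H-pyran-3-yl}-N-methoxy-N-methylpropanamide | CCc1oc(=O)c(CCC(=O)N(C)OC)c(OCC[Si](C)(C)C)c1C | intermediate
16 | (R)-5-lithio-2-(prop-1-en-2-yl)-2,3-dihydrofuran (lithiated dihydrofuran; not isolated) | C=C(C)[C@H]1CC=C([Li])O1 | intermediate
17 | (R)-3-{6-ethyl-5-methyl-2-oxo-4-[2-(trimethylsilyl)ethoxy]-2H-pyran-3-yl}-1-[5-(prop-1-en-2-yl)-4,5-dihydrofuran-2-yl]propan-1-one | C=C(C)[C@H]1CC=C(C(=O)CCc2c(OCC[Si](C)(C)C)c(C)c(CC)oc2=O)O1 | intermediate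
18 | 2-(trifluoroacetyl) derivative of 17 (trifluoroacetyl diketone, epimers at the new centre; not isolated) | C=C(C)[C@H]1CC=C(C(=O)C(Cc2c(OCC[Si](C)(C)C)c(C)c(CC)oc2=O)C(=O)C(F)(F)F)O1 | intermediate
19 | (R)-2-diazo-3-{6-ethyl-5-methyl-2-oxo-4-[2-(trimethylsilyl)ethoxy]-2H-pyran-3-yl}-1-[5-(prop-1-en-2-yl)-4,5-dihydrofuran-2-yl]propan-1-one | C=C(C)[C@H]1CC=C(C(=O)C(=[N+]=[N-])Cc2c(OCC[Si](C)(C)C)c(C)c(CC)oc2=O)O1 | intermediate
20 | trichloroethylene | ClC=C(Cl)Cl | starting material
21 | (E)-{2-[(1,2-dichlorovinyl)oxy]ethyl}trimethylsilane (dichlorovinyl ether; not isolated) | C[Si](C)(C)CCO/C(Cl)=C\Cl | intermediate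
22 | lithium 2-[2-(trimethylsilyl)ethoxy]ethynide (lithium alkynyl ether; not isolated) | C[Si](C)(C)CCOC#C[Li] | intermediate
23 | [2-(ethynyloxy)ethyl]trimethylsilane | C[Si](C)(C)CCOC#C | intermediate
24 | vinylketene from Wolff shift of 19: ketene carbon C4, α-carbon C7 bearing the pyranonylmethyl and the (R)-5-isopropenyl-4,5-dihydrofuran-2-yl groups (not isolated) | C=C(C)[C@H]1CC=C(C(=C=O)Cc2c(OCC[Si](C)(C)C)c(C)c(CC)oc2=O)O1 | intermediate
25 | 4-[(R)-5-isopropenyl-4,5-dihydrofuran-2-yl]-4-(pyranonylmethyl)-3-[2-(trimethylsilyl)ethoxy]cyclobut-2-en-1-one (epimers at C4 of the four-membered ring; not isolated) | C=C(C)[C@H]1CC=C(C2(Cc3c(OCC[Si](C)(C)C)c(C)c(CC)oc3=O)C(=O)C=C2OCC[Si](C)(C)C)O1 | intermediate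
26 | dienylketene from ring opening of 25, ketene arm and dihydrofuranyl group cis on the C6=C7 double bond (not isolated) | C=C(C)[C@H]1CC=C(/C(Cc2c(OCC[Si](C)(C)C)c(C)c(CC)oc2=O)=C(\C=C=O)OCC[Si](C)(C)C)O1 | intermediate
27 | (R)-7-({6-ethyl-5-methyl-2-oxo-4-[2-(trimethylsilyl)ethoxy]-2H-pyran-3-yl}methyl)-2-(prop-1-en-2-yl)-6-[2-(trimethylsilyl)ethoxy]-2,3-dihydrobenzofuran-4-ol | C=C(C)[C@H]1Cc2c(O)cc(OCC[Si](C)(C)C)c(Cc3c(OCC[Si](C)(C)C)c(C)c(CC)oc3=O)c2O1 | intermediate
28 | 5-carbaldehyde of 27 | C=C(C)[C@H]1Cc2c(O)c(C=O)c(OCC[Si](C)(C)C)c(Cc3c(OCC[Si](C)(C)C)c(C)c(CC)oc3=O)c2O1 | intermediate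
29 | isopropylmagnesium chloride | CC(C)[Mg]Cl | starting material
30 | 5-(1-hydroxy-2-methylpropyl) derivative of 27 (both carbinol epimers, 2R) | C=C(C)[C@H]1Cc2c(O)c(C(O)C(C)C)c(OCC[Si](C)(C)C)c(Cc3c(OCC[Si](C)(C)C)c(C)c(CC)oc3=O)c2O1 | intermediate
31 | 5-(2-methylpropanoyl) derivative of 27 (R) | C=C(C)[C@H]1Cc2c(O)c(C(=O)C(C)C)c(OCC[Si](C)(C)C)c(Cc3c(OCC[Si](C)(C)C)c(C)c(CC)oc3=O)c2O1 | intermediate
32 | (R)-3-{[4,6-dihydroxy-5-(2-methylpropanoyl)-2-(prop-1-en-2-yl)-2,3-dihydrobenzofuran-7-yl]methyl}-6-ethyl-4-hydroxy-5-methyl-2H-pyran-2-one | C=C(C)[C@H]1Cc2c(O)c(C(=O)C(C)C)c(O)c(Cc3c(O)c(C)c(CC)oc3=O)c2O1 | target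

**Step count**

Total: 15 steps. Longest linear sequence: 11 steps (steps 1, 2, 3, 4, 8, 9, 11, 12, 13, 14, 15).

**Steps most likely to fail**

1. Step 11. After loss of N2, a 1,2-hydride shift from the CH2 that links the carbene carbon to the pyranone may outrun the Wolff shift and give a conjugated enone, or the ketene may be consumed before the (2+2). The fallback removes that CH2 from the diazo ketone and attaches the pyranone last; it sets out from 8 (with 11 and 23) and comes back at 32.
 - Lithiated 16, made from 8 as in step 8, is acylated with N-methoxy-N-methylacetamide to give (R)-1-[5-(prop-1-en-2-yl)-4,5-dihydrofuran-2-yl]ethan-1-one F1.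
 - The diazo transfer of step 9 gives (R)-2-diazo-1-[5-(prop-1-en-2-yl)-4,5-dihydrofuran-2-yl]ethan-1-one F2, which has no hydrogen next to the carbene carbon.
 - Irradiation with 23 and heating as in step 11 should give (R)-2-(prop-1-en-2-yl)-6-[2-(trimethylsilyl)ethoxy]-2,3-dihydrobenzofuran-4-ol F3.
 - Ortho-formylation as in step 12 goes to C5, next to the free hydroxyl, and gives the 5-carbaldehyde F4; the organocerium addition of step 13 gives the carbinol F5; Dess–Martin oxidation gives the 5-(2-methylpropanoyl) compound F6.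
 - Bu4NF frees (R)-1-[4,6-dihydroxy-2-(prop-1-en-2-yl)-2,3-dihydrobenzofuran-5-yl]-2-methylpropan-1-one F7, in which only C7 is unsubstituted.
 - Methylene bridging of F7 with pyranone 11 and Eschenmoser's salt (dimethylmethylideneammonium iodide, MeCN) then gives 32. This is a Mannich-type alkylation through the 3-methylene-pyran-2,4-dione, an established way to join an acylphloroglucinol and a 4-hydroxy-2-pyranone through a CH2 group.

2. Step 8. t-BuLi may remove the allylic, oxygen-bearing C2–H instead of the vinylic C5–H, which would erode the configuration or open the ring, and vinyllithium 16 may metalate the 6-ethyl group of 15 instead of adding to the amide. The fallback uses a sulfone-stabilised anion; it sets out from 6 and comes back at 17.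
 - Lactol 6 and benzenesulfinic acid (CaCl2, CH2Cl2) give (5R)-2-(phenylsulfonyl)-5-(prop-1-en-2-yl)tetrahydrofuran F8.
 - n-BuLi at −78 °C removes only the hydrogen on the sulfonyl-bearing carbon, by far the most acidic one, and acylation with 15 gives the 2-acyl-2-sulfonyl tetrahydrofuran F9.
 - Loss of benzenesulfinic acid (DBU, CH2Cl2, or MgBr2·OEt2 and Et3N) installs the enol ether double bond and gives 17.

3. Step 13. β-Hydride transfer from the isopropyl reagent may reduce the hindered, chelated aldehyde, or the reagent may attack the pyranone carbonyl. The fallback brings the carbinol carbon in with the alkyne, so that steps 12 and 13 are not needed; it sets out from 22 (made from 14 and 20 as in step 10) and from 19, and comes back at 30.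
 - Lithium alkynyl ether 22 adds to isobutyraldehyde to give 4-methyl-1-[2-(trimethylsilyl)ethoxy]pent-1-yn-3-ol F10.
 - Et3SiCl and imidazole give its triethylsilyl ether F11.
 - Irradiation of 19 with F11 and heating as in step 11 should place the silyloxyalkyl carbon at C5 and give the phenol F12.
 - HF·pyridine (buffered with pyridine, THF, 0 °C) removes the triethylsilyl group and gives 30.

Further compounds
F1 | step 11 | (R)-1-[5-(prop-1-en-2-yl)-4,5-dihydrofuran-2-yl]ethan-1-one | C=C(C)[C@H]1CC=C(C(C)=O)O1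
F2 | step 11 | (R)-2-diazo-1-[5-(prop-1-en-2-yl)-4,5-dihydrofuran-2-yl]ethan-1-one | C=C(C)[C@H]1CC=C(C(=O)C=[N+]=[N-])O1
F3 | step 11 | (R)-2-(prop-1-en-2-yl)-6-[2-(trimethylsilyl)ethoxy]-2,3-dihydrobenzofuran-4-ol | C=C(C)[C@H]1Cc2c(O)cc(OCC[Si](C)(C)C)cc2O1
F4 | step 11 | (R)-4-hydroxy-2-(prop-1-en-2-yl)-6-[2-(trimethylsilyl)ethoxy]-2,3-dihydrobenzofuran-5-carbaldehyde | C=C(C)[C@H]1Cc2c(O)c(C=O)c(OCC[Si](C)(C)C)cc2O1
F5 | step 11 | (2R)-5-(1-hydroxy-2-methylpropyl)-2-(prop-1-en-2-yl)-6-[2-(trimethylsilyl)ethoxy]-2,3-dihydrobenzofuran-4-ol | C=C(C)[C@H]1Cc2c(O)c(C(O)C(C)C)c(OCC[Si](C)(C)C)cc2O1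
F6 | step 11 | (R)-1-{4-hydroxy-2-(prop-1-en-2-yl)-6-[2-(trimethylsilyl)ethoxy]-2,3-dihydrobenzofuran-5-yl}-2-methylpropan-1-one | C=C(C)[C@H]1Cc2c(O)c(C(=O)C(C)C)c(OCC[Si](C)(C)C)cc2O1
F7 | step 11 | (R)-1-[4,6-dihydroxy-2-(prop-1-en-2-yl)-2,3-dihydrobenzofuran-5-yl]-2-methylpropan-1-one | C=C(C)[C@H]1Cc2c(O)c(C(=O)C(C)C)c(O)cc2O1
F8 | step 8 | (5R)-2-(phenylsulfonyl)-5-(prop-1-en-2-yl)tetrahydrofuran | C=C(C)[C@H]1CCC(S(=O)(=O)c2ccccc2)O1
F9 | step 8 | 3-{6-ethyl-5-methyl-2-oxo-4-[2-(trimethylsilyl)ethoxy]-2H-pyran-3-yl}-1-[(5R)-2-(phenylsulfonyl)-5-(prop-1-en-2-yl)tetrahydrofuran-2-yl]propan-1-one | C=C(C)[C@H]1CCC(C(=O)CCc2c(OCC[Si](C)(C)C)c(C)c(CC)oc2=O)(S(=O)(=O)c2ccccc2)O1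
F10 | step 13 | 4-methyl-1-[2-(trimethylsilyl)ethoxy]pent-1-yn-3-ol | CC(C)C(O)C#COCC[Si](C)(C)C
F11 | step 13 | triethyl({4-methyl-1-[2-(trimethylsilyl)ethoxy]pent-1-yn-3-yl}oxy)silane | CC(C)C(O[Si](CC)(CC)CC)C#COCC[Si](C)(C)C
F12 | step 13 | (2R)-7-({6-ethyl-5-methyl-2-oxo-4-[2-(trimethylsilyl)ethoxy]-2H-pyran-3-yl}methyl)-5-[2-methyl-1-(triethylsilyloxy)propyl]-2-(prop-1-en-2-yl)-6-[2-(trimethylsilyl)ethoxy]-2,3-dihydrobenzofuran-4-ol | C=C(C)[C@H]1Cc2c(O)c(C(O[Si](CC)(CC)CC)C(C)C)c(OCC[Si](C)(C)C)c(Cc3c(OCC[Si](C)(C)C)c(C)c(CC)oc3=O)c2O1
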